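## Structural features

Septeremophilane E (44) is a trisnor-eremophilane. Two fused six-membered carbocycles, ring A (C1–C2–C3–C4–C5–C10) and ring B (C5–C6–C7–C8–C9–C10), share the C5–C10 bond, and C3 carries the ester oxygen of a (2E,4E,6R)-6-(hydroxymethyl)octa-2,4-dienoic acid (side chain C1'–C8', hydroxymethyl carbon C9'). Ring A holds three contiguous stereocentres, C3 (S, acyloxy), C4 (R, methyl C15) and the quaternary C5 (S, methyl C14), with the C3 oxygen and both methyl groups on the same face. The fourth stereocentre, C6', is remote and allylic to the dienoate. The unsaturation is one chromophore: C1=C2 and C9=C10 form a heteroannular diene conjugated with the C8 ketone, and ring B is completed by the C6=C7 enol of a 7,8-dione (a diosphenol). Fragile points are: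
- the acidic, easily oxidised and easily acylated diosphenol hydroxyl;
- the allylic C3 ester, whose C3–H is the ε-position of the trienone;
- the ε-hydrogen at C6' of the dienoate;
- the free primary alcohol.

The real difficulty is the quaternary C5 next to C4 and C3, combined with the need to raise ring B to a high oxidation level and to acylate C3 without touching the diosphenol. The key step exploits the diene C2=C1–C10=C9 that spans both rings. Its inner carbons C1 and C10 are the two carbons of an ethynyl group on C5, and its outer carbons C2 and C9 are the inner carbons of two vinyl groups, so both rings can be zipped up from a chain in which C3, C4 and C5 are already fixed.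

## Logic of the disconnections

**44 to 39.** The O–Si bond of the primary alcohol (44 from 43) and the C7–O bond (43 from 41 from 39) are cut first. The diosphenol would compete with the C3 hydroxyl in any acylation, so it is made last, from a plain ring-B ketone that already carries the ester. The gain is that 39 contains only a dienone and a protected side chain. The demand is kinetic enolisation at C7 in the presence of the dienoate, and two final steps that are not basic.

**39 to 27 and 37.** The ester bond C1'–O(C3) is cut. This is the convergent cut: it isolates C6' in 37 and leaves the three ring stereocentres in 27. The demand is acylation of a hindered allylic alcohol without isomerising the dienoate, and a masked hydroxyl in 37.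

**27 to 23 (key).** 27 goes back through 26 to 25 by functional-group changes only (C3 silyl ether, C8 carbinol). 25 is then cut at both double bonds of its diene, C9=C10 and C1=C2, which opens both rings and gives the acyclic dienyne 23. The design of 23 is improved over a bare dienyne in one respect: C8 already carries its oxygen as a free hydroxyl. This removes a late allylic C–H oxidation by a hexavalent chromium reagent next to a diene and an allylic silyl ether. It also activates for catalyst loading the very alkene that must react first, while the C3 silyl ether deactivates the other. The carbon skeleton (5-ethynyl-4,5-dimethyl-3-silyloxydeca-1,9-diene in eremophilane locants) and the two bonds formed are unchanged. The demand is site-selective initiation.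

**23 to 17 and 18.** 23 is cut at C8–C9 into 22 and 18. After unmasking and protection (22 from 21 from 20), it is cut at C3–H and C2–C3 (20 from 19 from 17 and 18). Both vinyl groups come from the same nucleophile, and C3 is set by 1,2-induction from C4 in a ketone reduction. The demand is Felkin–Anh control, and silylation of C3 before C8 is unmasked.

**17 to 14.** The C10≡C1 triple bond is cut back to a formyl group (16) and then to a propenyl group (14). A propenyl group is exactly what a [3,3] shift leaves on C5. The demand is that no other alkene exists at the ozonolysis stage, which is why both vinyl groups come later and C8 travels as a dioxolane.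

**12 to 9.** 14 comes from 12, and 12 is cut at C4–C5 to 9 (Ireland–Claisen retron). This is the one bond whose formation sets two adjacent centres, including the quaternary one, by chirality transfer from a carbinol. The ring-A stereochemistry is thereby reduced to one secondary alcohol and one alkene geometry. The demand is a (Z)-silyl ketene acetal and a chair transition state.

**9 to 1 and 2.** 9 is cut at the acyl–O bond into 7 and 8. 7 is cut at C5–C14 to 6, which returns to 4 by removing H and I across the alkene. 4 is cut at the sp–sp3 bond C5–C6 into 1 and 2. The carbinol configuration is bought, and the alkene geometry follows from stereospecific steps. The demand is retention in both the iodination and the coupling.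

**37 to 28 and 29.** 37 comes from 36, which is cut at C4'=C5' into 35 and a four-carbon phosphonate. 35 goes back through 34 and 33 to 32, which is cut at C6'–C9' to 30, itself from 28 and 29. The auxiliary gives a secure configuration at C6'. The demand is an aldehyde that is olefinated without epimerisation.

## Other disconnections considered

**Alternative 1:** The cut is the C8–C9 bond of ring B. Forward, the seco acid A2 (ring A complete, exocyclic methylene at C10, propanoic acid arm on C5) would be activated as a mixed fluorinated anhydride A3. Its acyl carbon would attack the methylene carbon C9 in a 6-endo closure, and proton loss from C9 would give the dienone benzoate A1. The diene of A2 (C9=C10–C1=C2) is a linearly conjugated semicyclic diene, not a cross-conjugated one. This matters because attack at its terminus gives an allyl cation spread over C10, C1 and C2.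
- In favour: C8 arrives directly as the ketone and no transition metal is needed. On the oxidation state of C8 it is the better plan by one step.
- Against: A2 must already contain ring A with C3, C4 and C5 and an acid-sensitive diene. The cation sits next to the C3 benzoate, which can participate or ionise, and capture of the cation by the counter-anion competes with proton loss.
- Comparison: it forms one ring and one bond, where the chosen plan forms two of each. It is cationic, where the chosen plan uses a neutral carbene that tolerates the allylic oxygen functions. Once the separate construction of ring A is counted, its step economy is at best equal. The two plans are equal in that neither key step creates a stereocentre.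

**Alternative 2:** The cuts are the C4'=C5' double bond and the C6'–C9' bond. The bond made by the hydroxymethylation is the one to the hydroxymethyl carbon C9'; the C6'–C7' bond to the ethyl group is already present in butanal A6. Forward, A6 and formaldehyde A7 would give (2S)-2-(hydroxymethyl)butanal A8 under prolinol silyl ether catalysis. A8 would be trapped in the same pot by the lithiated core phosphonocrotonate A5 to give the C7 silyl enol ether A4, which is desilylated to 44.
- In favour: the side chain is built in one operation instead of the seven steps that lead to 37, which is clearly better in step economy. Stereocontrol is catalytic. The diosphenol stays masked until a final fluoride step, which is equal to the chosen endgame.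
- Against: it disconnects only the side chain, so the core A5 still needs one of the other strategies. A8 is a free β-hydroxy aldehyde, and under the basic olefination its alkoxide can lose A7 by retro-aldol reaction or lose water, either of which would erode C6'. Water and excess A7 are incompatible with the phosphonate anion. The valuable core is exposed to a strong amide base at a stage where it carries a silyl enol ether and the ε-acidic C3–H.
- Comparison: the chosen plan spends more steps but sets C6' with an auxiliary, olefinates a configurationally robust silyl-protected aldehyde (35) with a cheap phosphonate, and joins the halves by a simple acylation.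

**Alternative 3:** The cut is the C1–C10 bond. Forward, the prochiral dienone A10 (C5 carrying methyl and the C4/C3 chain that ends in a (Z)-vinyl iodide) would undergo oxidative addition to a zerovalent palladium catalyst bearing a chiral bisphosphine. 6-exo carbopalladation of one enone arm and β-hydride elimination would give the trienone A9.
- In favour: C5 is created in the ring-closing step, so on stereocentre creation it is the better plan. A9 already has C8=O and C6=C7, so ring B is nearer the target oxidation level than in 25, which is also an advantage.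
- Against: C3 and C4 are already stereogenic, so the two arms are diastereotopic and the ligand may be matched or mismatched. After syn carbopalladation, palladium on C9 is anti to the only β-hydrogen (on C10). The elimination therefore needs prior epimerisation through the oxygen-bound palladium enolate, and protonation to the conjugate-addition product competes. A10 itself requires a bond from a branched carbon to a fully substituted dienone carbon.
- Comparison: it forms one ring and one bond against two of each. The chosen cascade has no stereochemical ambiguity because all centres are set beforehand by acyclic control. The step count is comparable, and the risk is concentrated in the key step.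

Key step: step 14

Remark on numbering: atoms carry eremophilane locants (C14 on C5, C15 on C4; side chain C1'–C8', hydroxymethyl carbon C9').
Remark on C8: it is carried in 23 and 25 as a mixture of epimers because it becomes a carbonyl carbon in 26.
Remark on descriptors: the C5 descriptor changes from R (25–27, 39, 41, 42) to S (43, 44) through a change of substituent priorities only. The key-step substrate and product map centre for centre onto 44.

## Route

Step 1
Reactants: 1 (2R)-but-3-yn-2-ol; 2 2-(2-bromoethyl)-1,3-dioxolane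
Product: 4 (2R)-6-(1,3-dioxolan-2-yl)hex-3-yn-2-ol, via dilithium alkynolate 3 (not isolated)
Conditions: n-BuLi (2.1 equiv), THF, −78 → 0 °C; DMPU, then 2, 0 °C → rt; aq. NH4Cl
Reagents that add atoms: none
Why: Double deprotonation (O–H, then the alkyne C–H) gives 3, whose acetylide carbon is far more nucleophilic than the lithium alkoxide, so the primary bromide is displaced at carbon (SN2 alkylation of a propargylic alcohol dianion). The carbinol stereocentre is not touched, and the dioxolane that masks C8 at the aldehyde level is inert to base.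

Step 2
Reactants: 4 (2R)-6-(1,3-dioxolan-2-yl)hex-3-yn-2-ol
Product: 6 (2R,3Z)-6-(1,3-dioxolan-2-yl)-4-iodohex-3-en-2-ol, via cyclic alkenylaluminate 5 (not isolated)
Conditions: NaAlH2(OCH2CH2OMe)2, THF, 0 °C → rt; EtOAc, then I2, −78 → 0 °C; aq. Na2S2O3
Reagents that add atoms: iodine, [I][I]
Why: Hydroxyl-directed trans-hydroalumination of a propargylic alcohol delivers hydride to the proximal alkyne carbon and holds aluminium on the distal one in the five-membered chelate 5; iodinolysis of the C–Al bond occurs with retention. Iodine therefore ends cis to the carbinol carbon (Z), which fixes the later alkene geometry; the acetal and the stereocentre are untouched.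

Step 3
Reactants: 6 (2R,3Z)-6-(1,3-dioxolan-2-yl)-4-iodohex-3-en-2-ol
Product: 7 (2R,3E)-6-(1,3-dioxolan-2-yl)-4-methylhex-3-en-2-ol
Conditions: Me2CuLi (from MeLi and CuI, 4 equiv), Et2O, −20 → 0 °C
Reagents that add atoms: lithium dimethylcuprate, [Li+].C[Cu-]C
Why: Coupling of a vinyl iodide with a lithium dialkylcuprate proceeds with retention of alkene geometry, so the methyl group (C14) replaces iodine cis to the carbinol carbon and the chain stays trans (E). Excess cuprate absorbs the O–H; the acetal is inert.

Step 4
Reactants: 7 (2R,3E)-6-(1,3-dioxolan-2-yl)-4-methylhex-3-en-2-ol; 8 propanoyl chloride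
Product: 9 (2R,3E)-6-(1,3-dioxolan-2-yl)-4-methylhex-3-en-2-yl propanoate
Conditions: pyridine, DMAP (cat.), CH2Cl2, 0 °C → rt
Reagents that add atoms: none
Why: DMAP-catalysed O-acylation of a secondary allylic alcohol with an acid chloride; the buffered, non-ionising conditions leave the carbinol configuration and the acetal untouched.

Step 5
Reactants: 9 (2R,3E)-6-(1,3-dioxolan-2-yl)-4-methylhex-3-en-2-yl propanoate
Product: 12 (2R,3S,4E)-3-[2-(1,3-dioxolan-2-yl)ethyl]-2,3-dimethylhex-4-enoic acid, via silyl ketene acetal 10 (not isolated), via trimethylsilyl ester 11 (not isolated)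
Conditions: LiN(iPr)2, THF/DMPU (2:1), −78 °C; Me3SiCl, Et3N, −78 °C → rt, then 50 °C; H2O, pH 4
Reagents that add atoms: none
Why: Ireland–Claisen rearrangement: enolisation in THF/DMPU and O-silylation should give the (Z)-silyl ketene acetal 10, which rearranges through a chair with the carbinol methyl equatorial, the C14 methyl axial and the enol methyl equatorial. The C4–C5 bond thus forms on one face of the E-alkene, transferring the carbinol chirality to the quaternary C5 (3S) and fixing C4 (2R) relative to it, while the new alkene is E. Silyl ester 11 is hydrolysed on mildly acidic work-up, which the dioxolane tolerates.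

Step 6
Reactants: 12 (2R,3S,4E)-3-[2-(1,3-dioxolan-2-yl)ethyl]-2,3-dimethylhex-4-enoic acid
Product: 14 (2R,3S,4E)-3-[2-(1,3-dioxolan-2-yl)ethyl]-N-methoxy-N,2,3-trimethylhex-4-enamide, via acyl imidazole 13 (not isolated)
Conditions: 1,1'-carbonyldiimidazole, CH2Cl2, rt; MeNH(OMe)·HCl, rt
Reagents that add atoms: N,O-dimethylhydroxylamine hydrochloride, CNOC.Cl
Why: Amide coupling through an acyl imidazole avoids acid chlorides and strong base, so the α-centre (C4) is not epimerised and the acetal survives. The Weinreb amide later stops vinyl addition at the ketone stage.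

Step 7
Reactants: 14 (2R,3S,4E)-3-[2-(1,3-dioxolan-2-yl)ethyl]-N-methoxy-N,2,3-trimethylhex-4-enamide
Product: 16 (2R,3R)-5-(1,3-dioxolan-2-yl)-3-formyl-N-methoxy-N,2,3-trimethylpentanamide, via ozonide 15 (not isolated)
Conditions: O3, CH2Cl2, −78 °C; PPh3, −78 °C → rt
Reagents that add atoms: ozone, [O-][O+]=O
Why: Ozonolysis with reductive work-up: the propenyl group is the only C=C bond in 14, so it is cleaved cleanly to the aldehyde (C10), which has no α-hydrogen and cannot epimerise. Amide and acetal are inert to ozone at −78 °C if over-ozonation is avoided.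

Step 8
Reactants: 16 (2R,3R)-5-(1,3-dioxolan-2-yl)-3-formyl-N-methoxy-N,2,3-trimethylpentanamide
Product: 17 (2R,3R)-3-[2-(1,3-dioxolan-2-yl)ethyl]-N-methoxy-N,2,3-trimethylpent-4-ynamide
Conditions: dimethyl (1-diazo-2-oxopropyl)phosphonate, K2CO3, MeOH, 0 °C → rt
Reagents that add atoms: dimethyl (1-diazo-2-oxopropyl)phosphonate, CC(=O)C(=[N+]=[N-])P(=O)(OC)OC
Why: Ohira–Bestmann homologation: the diazomethylphosphonate anion released by methanolysis adds to the aldehyde, and loss of phosphate and nitrogen with 1,2-hydride shift gives the terminal alkyne (C10≡C1). The carbonate conditions suit a non-enolisable aldehyde and do not disturb the amide α-centre.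

Step 9
Reactants: 17 (2R,3R)-3-[2-(1,3-dioxolan-2-yl)ethyl]-N-methoxy-N,2,3-trimethylpent-4-ynamide; 18 vinylmagnesium bromide
Product: 19 (4R,5R)-7-(1,3-dioxolan-2-yl)-5-ethynyl-4,5-dimethylhept-1-en-3-one
Conditions: CH2=CHMgBr (3 equiv), THF, −20 → 0 °C; inverse quench into cold aq. NaHSO4
Reagents that add atoms: none
Why: Grignard addition to a Weinreb amide stops at the chelated tetrahedral intermediate, which collapses to the vinyl ketone only on quench; one equivalent of 18 is consumed by the alkyne C–H. The cold acidic inverse quench removes the liberated amine before it can add to the enone, and C4 is configurationally safe in the magnesium chelate.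

Step 10
Reactants: 19 (4R,5R)-7-(1,3-dioxolan-2-yl)-5-ethynyl-4,5-dimethylhept-1-en-3-one
Product: 20 (3S,4R,5R)-7-(1,3-dioxolan-2-yl)-5-ethynyl-4,5-dimethylhept-1-en-3-ol
Conditions: NaBH4, CeCl3·7H2O, MeOH, −78 °C
Reagents that add atoms: none
Why: Luche 1,2-reduction with Felkin–Anh 1,2-induction: the quaternary C5 is the large group and lies anti to the incoming hydride, with the C4 methyl inside and hydrogen outside. This should give the (3S)-alcohol, in which C3–O and the C4 methyl have the relationship that becomes cis in ring A. The cerium salt suppresses conjugate reduction; alkyne and acetal are inert.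

Step 11
Reactants: 20 (3S,4R,5R)-7-(1,3-dioxolan-2-yl)-5-ethynyl-4,5-dimethylhept-1-en-3-ol
Product: 21 tert-butyl{[(3S,4R,5R)-7-(1,3-dioxolan-2-yl)-5-ethynyl-4,5-dimethylhept-1-en-3-yl]oxy}dimethylsilane
Conditions: t-BuMe2SiCl, imidazole, DMAP (cat.), DMF, 40 °C
Reagents that add atoms: tert-butyl(chloro)dimethylsilane, CC(C)(C)[Si](C)(C)Cl
Why: Silylation of the hindered secondary allylic alcohol under neutral imidazole conditions (a silyl triflate is avoided because it can open the dioxolane). The bulky silyl ether protects C3 and later keeps ruthenium off the ring-A alkene.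

Step 12
Reactants: 21 tert-butyl{[(3S,4R,5R)-7-(1,3-dioxolan-2-yl)-5-ethynyl-4,5-dimethylhept-1-en-3-yl]oxy}dimethylsilane
Product: 22 (4R,5R,6S)-6-{[tert-butyl(dimethyl)silyl]oxy}-4-ethynyl-4,5-dimethyloct-7-enal
Conditions: pyridinium p-toluenesulfonate, acetone/H2O, 55 °C
Reagents that add atoms: water, O
Why: Acid-catalysed acetal hydrolysis releases the C8 aldehyde. Pyridinium tosylate in wet acetone is mild enough to spare the hindered secondary silyl ether, the allylic system and the alkyne.

Step 13
Reactants: 22 (4R,5R,6S)-6-{[tert-butyl(dimethyl)silyl]oxy}-4-ethynyl-4,5-dimethyloct-7-enal; 18 vinylmagnesium bromide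
Product: 23 (3RS,6R,7R,8S)-8-{[tert-butyl(dimethyl)silyl]oxy}-6-ethynyl-6,7-dimethyldeca-1,9-dien-3-ol
Conditions: CH2=CHMgBr (2.5 equiv), THF, −78 → −40 °C; aq. NH4Cl
Reagents that add atoms: none
Why: Grignard addition to the aldehyde makes the C8–C9 bond and the second terminal alkene; the first equivalent of 18 is consumed by the alkyne C–H. The new carbinol centre needs no control because C8 becomes a carbonyl carbon in step 15, and the free hydroxyl is wanted for the next step.

Step 14
Reactants: 23 (3RS,6R,7R,8S)-8-{[tert-butyl(dimethyl)silyl]oxy}-6-ethynyl-6,7-dimethyldeca-1,9-dien-3-ol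
Product: 25 (2RS,4aR,5R,6S)-6-{[tert-butyl(dimethyl)silyl]oxy}-4a,5-dimethyl-2,3,4,4a,5,6-hexahydronaphthalen-2-ol, via ruthenium vinylcarbene 24 (not isolated)
Conditions: second-generation Grubbs catalyst RuCl2(=CHPh)(PCy3)(H2IMes) (10 mol %), CH2Cl2 (0.005 M), 40 °C, argon
Reagents that add atoms: none
Why: Tandem ring-closing dienyne metathesis, whose closest known relative is the ene–yne–ene cascade of acyclic dienynes to fused bicyclic 1,3-dienes with second-generation ruthenium carbenes. Ruthenium is loaded on the C9 alkene, which is monosubstituted, remote from branching and carries a free allylic hydroxyl at C8 that speeds loading, whereas the C2 alkene is shielded by the C3 silyl ether and the branched C4. The C9 alkylidene adds across the ethynyl group on C5 in the exo mode (cycloaddition, then cycloreversion), making C9=C10, closing six-membered ring B (C5–C6–C7–C8–C9–C10) and leaving the vinylcarbene 24 on C1. Carbene 24 then closes onto the C2 alkene by six-membered ring-closing metathesis, making C1=C2 and ring A (C1–C2–C3–C4–C5–C10) and expelling the terminal CH2 as ethene. No stereocentre is created: C3, C4 and C5 are spectators and C8 is an inconsequential epimer mixture. The selectivity needed is the site of initiation, because loading at the ring-A alkene would close a five-membered ring onto the alkyne and end in a 5–7 skeleton; it is secured by the hindered silyl ether arm against the activated hydroxy-allyl arm. High dilution suppresses cross-metathesis, and direct closure between the two alkenes would need an eight-membered ring and cannot compete.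

Step 15
Reactants: 25 (2RS,4aR,5R,6S)-6-{[tert-butyl(dimethyl)silyl]oxy}-4a,5-dimethyl-2,3,4,4a,5,6-hexahydronaphthalen-2-ol
Product: 26 (4aR,5R,6S)-6-{[tert-butyl(dimethyl)silyl]oxy}-4a,5-dimethyl-4,4a,5,6-tetrahydronaphthalen-2(3H)-one
Conditions: MnO2 (activated, excess), CH2Cl2, rt
Reagents that add atoms: none
Why: MnO2 oxidises allylic alcohols selectively; the dienylic C8 carbinol gives the linearly conjugated dienone and both C8 epimers converge. The neutral conditions spare the silyl ether and avoid ionisation of the dienylic alcohol.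

Step 16
Reactants: 26 (4aR,5R,6S)-6-{[tert-butyl(dimethyl)silyl]oxy}-4a,5-dimethyl-4,4a,5,6-tetrahydronaphthalen-2(3H)-one
Product: 27 (4aR,5R,6S)-6-hydroxy-4a,5-dimethyl-4,4a,5,6-tetrahydronaphthalen-2(3H)-one
Conditions: HF·pyridine, pyridine, THF, 0 °C → rt
Reagents that add atoms: none
Why: Buffered fluoride cleaves the Si–O bond of the secondary silyl ether without base-induced enolisation of the dienone. The C3–O bond is not broken, so the (S) configuration is retained.

Step 17
Reactants: 28 (4R)-4-benzyl-1,3-oxazolidin-2-one; 29 butanoyl chloride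
Product: 30 (4R)-4-benzyl-3-butanoyl-1,3-oxazolidin-2-one
Conditions: Et3N, DMAP (cat.), CH2Cl2, 0 °C → rt
Reagents that add atoms: none
Why: N-Acylation of the oxazolidinone by the acid chloride under amine/DMAP catalysis; no stereocentre is affected.

Step 18
Reactants: 30 (4R)-4-benzyl-3-butanoyl-1,3-oxazolidin-2-one
Product: 32 (4R)-4-benzyl-3-[(2S)-2-(hydroxymethyl)butanoyl]-1,3-oxazolidin-2-one, via titanium enolate 31 (not isolated)
Conditions: TiCl4, i-Pr2NEt, CH2Cl2, 0 °C; 1,3,5-trioxane, TiCl4, 0 °C
Reagents that add atoms: 1,3,5-trioxane, C1OCOCO1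
Why: Soft enolisation gives the chelated (Z)-enolate 31, which is attacked on the face opposite the benzyl group by the oxocarbenium species released from trioxane by TiCl4 (auxiliary-controlled hydroxymethylation). With the (R)-auxiliary this should set the (2S) centre, which is C6' (R) of the target once the carbonyl carbon has become the diene terminus.

Step 19
Reactants: 32 (4R)-4-benzyl-3-[(2S)-2-(hydroxymethyl)butanoyl]-1,3-oxazolidin-2-one
Product: 33 (4R)-4-benzyl-3-[(2S)-2-({[tert-butyl(dimethyl)silyl]oxy}methyl)butanoyl]-1,3-oxazolidin-2-one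
Conditions: t-BuMe2SiCl, imidazole, CH2Cl2, rt
Reagents that add atoms: tert-butyl(chloro)dimethylsilane, CC(C)(C)[Si](C)(C)Cl
Why: Silylation of a primary alcohol; the near-neutral conditions avoid retro-aldol loss of formaldehyde from the β-hydroxy imide.

Step 20
Reactants: 33 (4R)-4-benzyl-3-[(2S)-2-({[tert-butyl(dimethyl)silyl]oxy}methyl)butanoyl]-1,3-oxazolidin-2-one
Product: 34 (2R)-2-({[tert-butyl(dimethyl)silyl]oxy}methyl)butan-1-ol
Conditions: LiBH4, H2O (1 equiv), Et2O, 0 °C
Reagents that add atoms: none
Why: Reductive cleavage of the N-acyl oxazolidinone gives the primary alcohol and returns the auxiliary. The stereocentre is not enolised, and the low temperature guards against 1,3-silyl migration, which would erode the configuration.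

Step 21
Reactants: 34 (2R)-2-({[tert-butyl(dimethyl)silyl]oxy}methyl)butan-1-ol
Product: 35 (2S)-2-({[tert-butyl(dimethyl)silyl]oxy}methyl)butanal
Conditions: Dess–Martin periodinane, NaHCO3, CH2Cl2, 0 °C → rt
Reagents that add atoms: none
Why: Buffered periodinane oxidation gives the α-branched aldehyde without epimerisation (an ethyl analogue of the widely used 3-silyloxy-2-methylpropanal); it is used at once.

Step 22
Reactants: 35 (2S)-2-({[tert-butyl(dimethyl)silyl]oxy}methyl)butanal
Product: 36 ethyl (2E,4E,6R)-6-({[tert-butyl(dimethyl)silyl]oxy}methyl)octa-2,4-dienoate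
Conditions: triethyl 4-phosphonocrotonate, LiN(SiMe3)2, THF, −78 → 0 °C
Reagents that add atoms: triethyl 4-phosphonocrotonate, CCOC(=O)/C=C/CP(=O)(OCC)OCC
Why: Vinylogous Horner–Wadsworth–Emmons olefination: the lithiated phosphonate adds through the carbon bearing phosphorus and loses phosphate to form the C4'=C5' bond with E geometry, the C2'=C3' bond being E from the reagent. At −78 °C the α-stereocentre of 35 is not epimerised.

Step 23
Reactants: 36 ethyl (2E,4E,6R)-6-({[tert-butyl(dimethyl)silyl]oxy}methyl)octa-2,4-dienoate
Product: 37 (2E,4E,6R)-6-({[tert-butyl(dimethyl)silyl]oxy}methyl)octa-2,4-dienoic acid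
Conditions: LiOH, THF/MeOH/H2O, rt; aq. HCl to pH 4
Reagents that add atoms: lithium hydroxide, [Li+].[OH-]
Why: Saponification of the ethyl ester; hydroxide is not basic enough to remove the ε-hydrogen, so the diene geometry and C6' are retained. The primary silyl ether survives brief acidification to pH 4.

Step 24
Reactants: 27 (4aR,5R,6S)-6-hydroxy-4a,5-dimethyl-4,4a,5,6-tetrahydronaphthalen-2(3H)-one; 37 (2E,4E,6R)-6-({[tert-butyl(dimethyl)silyl]oxy}methyl)octa-2,4-dienoic acid
Product: 39 (1R,2S,8aR)-1,8a-dimethyl-6-oxo-1,2,6,7,8,8a-hexahydronaphthalen-2-yl (2E,4E,6R)-6-({[tert-butyl(dimethyl)silyl]oxy}methyl)octa-2,4-dienoate, via mixed anhydride 38 (not isolated)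
Conditions: 2,4,6-trichlorobenzoyl chloride, Et3N, THF, rt; then 27, DMAP, toluene, rt
Reagents that add atoms: none
Why: Yamaguchi esterification: 37 is activated as the mixed anhydride 38 and DMAP transfers the dienoyl group to the hindered allylic C3 hydroxyl, with retention at C3 because the C–O bond is not broken. 27 has no other nucleophilic site, which is why the ester is installed before the diosphenol exists.

Step 25
Reactants: 39 (1R,2S,8aR)-1,8a-dimethyl-6-oxo-1,2,6,7,8,8a-hexahydronaphthalen-2-yl (2E,4E,6R)-6-({[tert-butyl(dimethyl)silyl]oxy}methyl)octa-2,4-dienoate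
Product: 41 (1R,2S,7RS,8aR)-7-hydroxy-1,8a-dimethyl-6-oxo-1,2,6,7,8,8a-hexahydronaphthalen-2-yl (2E,4E,6R)-6-({[tert-butyl(dimethyl)silyl]oxy}methyl)octa-2,4-dienoate, via lithium enolate 40 (not isolated)
Conditions: LiN(SiMe3)2, THF, −78 °C; 2-(phenylsulfonyl)-3-phenyloxaziridine, −78 °C; aq. NH4Cl
Reagents that add atoms: 2-(phenylsulfonyl)-3-phenyloxaziridine, O=S(=O)(c1ccccc1)N1OC1c1ccccc1
Why: Kinetic deprotonation of the dienone at −78 °C occurs at the α'-methylene C7 to give the cross-conjugated enolate 40; the ε-hydrogens at C3 and at C6' are kinetically much less accessible. Electrophilic oxygen transfer from the N-sulfonyloxaziridine then gives the α-hydroxy ketone. The new C7 centre needs no control because it becomes sp2 in the next step.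

Step 26
Reactants: 41 (1R,2S,7RS,8aR)-7-hydroxy-1,8a-dimethyl-6-oxo-1,2,6,7,8,8a-hexahydronaphthalen-2-yl (2E,4E,6R)-6-({[tert-butyl(dimethyl)silyl]oxy}methyl)octa-2,4-dienoate
Product: 43 (1R,2S,8aS)-7-hydroxy-1,8a-dimethyl-6-oxo-1,2,6,8a-tetrahydronaphthalen-2-yl (2E,4E,6R)-6-({[tert-butyl(dimethyl)silyl]oxy}methyl)octa-2,4-dienoate, via diketone 42 (not isolated)
Conditions: Dess–Martin periodinane, NaHCO3, CH2Cl2, 0 °C → rt
Reagents that add atoms: none
Why: Oxidation of the α-ketol gives the 7,8-dione 42, which enolises only towards C6 (C5 is quaternary) to the fully conjugated diosphenol. The buffered conditions leave the silyl ether, the allylic ester and the dienoate untouched.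

Step 27
Reactants: 43 (1R,2S,8aS)-7-hydroxy-1,8a-dimethyl-6-oxo-1,2,6,8a-tetrahydronaphthalen-2-yl (2E,4E,6R)-6-({[tert-butyl(dimethyl)silyl]oxy}methyl)octa-2,4-dienoate
Product: 44 Septeremophilane E
Conditions: HF·pyridine, pyridine, THF, 0 °C → rt
Reagents that add atoms: none
Why: Fluoride cleavage of the primary silyl ether under buffered, weakly acidic conditions that the diosphenol, the allylic ester and the dienoate should tolerate; no stereocentre is affected.

## Compound list

1 | (2R)-but-3-yn-2-ol | C[C@@H](O)C#C | starting material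
2 | 2-(2-bromoethyl)-1,3-dioxolane | BrCCC1OCCO1 | starting material
3 | dilithium alkynolate of 1 (lithium (2R)-4-lithiobut-3-yn-2-olate) | C[C@@H](O[Li])C#C[Li] | intermediate (not isolated)
4 | (2R)-6-(1,3-dioxolan-2-yl)hex-3-yn-2-ol | C[C@@H](O)C#CCCC1OCCO1 | intermediate
5 | cyclic alkenylaluminate: sodium (5R)-3-[2-(1,3-dioxolan-2-yl)ethyl]-2,2-bis(2-methoxyethoxy)-5-methyl-2,5-dihydro-1,2-oxaluminol-2-uide | C[C@@H]1C=C(CCC2OCCO2)[Al-](OCCOC)(OCCOC)O1.[Na+] | intermediate (not isolated)
6 | (2R,3Z)-6-(1,3-dioxolan-2-yl)-4-iodohex-3-en-2-ol | C[C@@H](O)/C=C(\I)CCC1OCCO1 | intermediate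
7 | (2R,3E)-6-(1,3-dioxolan-2-yl)-4-methylhex-3-en-2-ol | C[C@@H](O)/C=C(\C)CCC1OCCO1 | intermediate
8 | propanoyl chloride | CCC(=O)Cl | starting material
9 | (2R,3E)-6-(1,3-dioxolan-2-yl)-4-methylhex-3-en-2-yl propanoate | CCC(=O)O[C@H](C)/C=C(\C)CCC1OCCO1 | intermediate
10 | silyl ketene acetal: {[(1Z)-1-{[(2R,3E)-6-(1,3-dioxolan-2-yl)-4-methylhex-3-en-2-yl]oxy}prop-1-en-1-yl]oxy}trimethylsilane | C/C=C(\O[Si](C)(C)C)O[C@H](C)/C=C(\C)CCC1OCCO1 | intermediate (not isolated)
11 | trimethylsilyl (2R,3S,4E)-3-[2-(1,3-dioxolan-2-yl)ethyl]-2,3-dimethylhex-4-enoate | C[Si](C)(C)OC(=O)[C@H](C)[C@](C)(/C=C/C)CCC1OCCO1 | intermediate (not isolated)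
12 | (2R,3S,4E)-3-[2-(1,3-dioxolan-2-yl)ethyl]-2,3-dimethylhex-4-enoic acid | OC(=O)[C@H](C)[C@](C)(/C=C/C)CCC1OCCO1 | intermediate
13 | acyl imidazole: (2R,3S,4E)-3-[2-(1,3-dioxolan-2-yl)ethyl]-1-(1H-imidazol-1-yl)-2,3-dimethylhex-4-en-1-one | O=C([C@H](C)[C@](C)(/C=C/C)CCC1OCCO1)n1ccnc1 | intermediate (not isolated)
14 | (2R,3S,4E)-3-[2-(1,3-dioxolan-2-yl)ethyl]-N-methoxy-N,2,3-trimethylhex-4-enamide | CON(C)C(=O)[C@H](C)[C@](C)(/C=C/C)CCC1OCCO1 | intermediate
15 | ozonide: (2R,3R)-5-(1,3-dioxolan-2-yl)-N-methoxy-N,2,3-trimethyl-3-(5-methyl-1,2,4-trioxolan-3-yl)pentanamide | CON(C)C(=O)[C@H](C)[C@](C)(C1OOC(C)O1)CCC1OCCO1 | intermediate (not isolated)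
16 | (2R,3R)-5-(1,3-dioxolan-2-yl)-3-formyl-N-methoxy-N,2,3-trimethylpentanamide | CON(C)C(=O)[C@H](C)[C@](C)(C=O)CCC1OCCO1 | intermediate
17 | (2R,3R)-3-[2-(1,3-dioxolan-2-yl)ethyl]-N-methoxy-N,2,3-trimethylpent-4-ynamide | CON(C)C(=O)[C@H](C)[C@](C)(C#C)CCC1OCCO1 | intermediate
18 | vinylmagnesium bromide | C=C[Mg]Br | starting material
19 | (4R,5R)-7-(1,3-dioxolan-2-yl)-5-ethynyl-4,5-dimethylhept-1-en-3-one | C=CC(=O)[C@H](C)[C@](C)(C#C)CCC1OCCO1 | intermediate
20 | (3S,4R,5R)-7-(1,3-dioxolan-2-yl)-5-ethynyl-4,5-dimethylhept-1-en-3-ol | C=C[C@H](O)[C@H](C)[C@](C)(C#C)CCC1OCCO1 | intermediate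
21 | tert-butyl{[(3S,4R,5R)-7-(1,3-dioxolan-2-yl)-5-ethynyl-4,5-dimethylhept-1-en-3-yl]oxy}dimethylsilane | CC(C)(C)[Si](C)(C)O[C@@H](C=C)[C@H](C)[C@](C)(C#C)CCC1OCCO1 | intermediate
22 | (4R,5R,6S)-6-{[tert-butyl(dimethyl)silyl]oxy}-4-ethynyl-4,5-dimethyloct-7-enal | CC(C)(C)[Si](C)(C)O[C@@H](C=C)[C@H](C)[C@](C)(C#C)CCC=O | intermediate
23 | (3RS,6R,7R,8S)-8-{[tert-butyl(dimethyl)silyl]oxy}-6-ethynyl-6,7-dimethyldeca-1,9-dien-3-ol (key-step precursor) | CC(C)(C)[Si](C)(C)O[C@@H](C=C)[C@H](C)[C@](C)(C#C)CCC(O)C=C | intermediate
24 | ruthenium vinylcarbene (ring B closed, carbene on C1, RuCl2(H2IMes) fragment) | C=C[C@H](O[Si](C)(C)C(C)(C)C)[C@H](C)[C@@]1(C)CCC(O)C=C1C=[Ru](Cl)(Cl)=C1N(c2c(C)cc(C)cc2C)CCN1c1c(C)cc(C)cc1C | intermediate (not isolated)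
25 | (2RS,4aR,5R,6S)-6-{[tert-butyl(dimethyl)silyl]oxy}-4a,5-dimethyl-2,3,4,4a,5,6-hexahydronaphthalen-2-ol (key-step product) | CC(C)(C)[Si](C)(C)O[C@H]1C=CC2=CC(O)CC[C@]2(C)[C@H]1C | intermediate
26 | (4aR,5R,6S)-6-{[tert-butyl(dimethyl)silyl]oxy}-4a,5-dimethyl-4,4a,5,6-tetrahydronaphthalen-2(3H)-one | CC(C)(C)[Si](C)(C)O[C@H]1C=CC2=CC(=O)CC[C@]2(C)[C@H]1C | intermediate
27 | (4aR,5R,6S)-6-hydroxy-4a,5-dimethyl-4,4a,5,6-tetrahydronaphthalen-2(3H)-one | O[C@H]1C=CC2=CC(=O)CC[C@]2(C)[C@H]1C | intermediate
28 | (4R)-4-benzyl-1,3-oxazolidin-2-one | O=C1N[C@H](Cc2ccccc2)CO1 | starting material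
29 | butanoyl chloride | CCCC(=O)Cl | starting material
30 | (4R)-4-benzyl-3-butanoyl-1,3-oxazolidin-2-one | CCCC(=O)N1[C@H](Cc2ccccc2)COC1=O | intermediate
31 | titanium enolate: trichlorotitanium (Z)-enolate of 30 | CC/C=C(\O[Ti](Cl)(Cl)Cl)N1[C@H](Cc2ccccc2)COC1=O | intermediate (not isolated)
32 | (4R)-4-benzyl-3-[(2S)-2-(hydroxymethyl)butanoyl]-1,3-oxazolidin-2-one | CC[C@@H](CO)C(=O)N1[C@H](Cc2ccccc2)COC1=O | intermediate
33 | (4R)-4-benzyl-3-[(2S)-2-({[tert-butyl(dimethyl)silyl]oxy}methyl)butanoyl]-1,3-oxazolidin-2-one | CC[C@@H](CO[Si](C)(C)C(C)(C)C)C(=O)N1[C@H](Cc2ccccc2)COC1=O | intermediate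
34 | (2R)-2-({[tert-butyl(dimethyl)silyl]oxy}methyl)butan-1-ol | CC[C@H](CO)CO[Si](C)(C)C(C)(C)C | intermediate
35 | (2S)-2-({[tert-butyl(dimethyl)silyl]oxy}methyl)butanal | CC[C@H](C=O)CO[Si](C)(C)C(C)(C)C | intermediate
36 | ethyl (2E,4E,6R)-6-({[tert-butyl(dimethyl)silyl]oxy}methyl)octa-2,4-dienoate | CC[C@H](/C=C/C=C/C(=O)OCC)CO[Si](C)(C)C(C)(C)C | intermediate
37 | (2E,4E,6R)-6-({[tert-butyl(dimethyl)silyl]oxy}methyl)octa-2,4-dienoic acid | CC[C@H](/C=C/C=C/C(=O)O)CO[Si](C)(C)C(C)(C)C | intermediate
38 | mixed anhydride of 37 with 2,4,6-trichlorobenzoic acid | CC[C@H](/C=C/C=C/C(=O)OC(=O)c1c(Cl)cc(Cl)cc1Cl)CO[Si](C)(C)C(C)(C)C | intermediate (not isolated)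
39 | (1R,2S,8aR)-1,8a-dimethyl-6-oxo-1,2,6,7,8,8a-hexahydronaphthalen-2-yl (2E,4E,6R)-6-({[tert-butyl(dimethyl)silyl]oxy}methyl)octa-2,4-dienoate | CC[C@H](/C=C/C=C/C(=O)O[C@H]1C=CC2=CC(=O)CC[C@]2(C)[C@H]1C)CO[Si](C)(C)C(C)(C)C | intermediate
40 | lithium enolate of 39 (cross-conjugated, C7=C8–OLi) | CC[C@H](/C=C/C=C/C(=O)O[C@H]1C=CC2=CC(O[Li])=CC[C@]2(C)[C@H]1C)CO[Si](C)(C)C(C)(C)C | intermediate (not isolated)
41 | (1R,2S,7RS,8aR)-7-hydroxy-1,8a-dimethyl-6-oxo-1,2,6,7,8,8a-hexahydronaphthalen-2-yl (2E,4E,6R)-6-({[tert-butyl(dimethyl)silyl]oxy}methyl)octa-2,4-dienoate | CC[C@H](/C=C/C=C/C(=O)O[C@H]1C=CC2=CC(=O)C(O)C[C@]2(C)[C@H]1C)CO[Si](C)(C)C(C)(C)C | intermediate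
42 | diketone: (1R,2S,8aR)-1,8a-dimethyl-6,7-dioxo-1,2,6,7,8,8a-hexahydronaphthalen-2-yl (2E,4E,6R)-6-({[tert-butyl(dimethyl)silyl]oxy}methyl)octa-2,4-dienoate | CC[C@H](/C=C/C=C/C(=O)O[C@H]1C=CC2=CC(=O)C(=O)C[C@]2(C)[C@H]1C)CO[Si](C)(C)C(C)(C)C | intermediate (not isolated)
43 | (1R,2S,8aS)-7-hydroxy-1,8a-dimethyl-6-oxo-1,2,6,8a-tetrahydronaphthalen-2-yl (2E,4E,6R)-6-({[tert-butyl(dimethyl)silyl]oxy}methyl)octa-2,4-dienoate | CC[C@H](/C=C/C=C/C(=O)O[C@H]1C=CC2=CC(=O)C(O)=C[C@]2(C)[C@H]1C)CO[Si](C)(C)C(C)(C)C | intermediate
44 | Septeremophilane E: (1R,2S,8aS)-7-hydroxy-1,8a-dimethyl-6-oxo-1,2,6,8a-tetrahydronaphthalen-2-yl (2E,4E,6R)-6-(hydroxymethyl)octa-2,4-dienoate | CC[C@H](/C=C/C=C/C(=O)O[C@H]1C=CC2=CC(=O)C(O)=C[C@]2(C)[C@H]1C)CO | target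

## Step count and least certain steps

Total step count: 27. Longest linear sequence: 20 steps (steps 1–16, then 24–27). The side-chain branch (steps 17–23) has 7 steps and joins at step 24.

**Step 14 (key step).** Ruthenium may load on the ring-A alkene, or add to the alkyne first with the wrong regiochemistry; either leads to five-membered closure and a 5–7 skeleton. The cascade may also stall after ring B, so that the vinylcarbene is intercepted between molecules, and ruthenium hydride species may isomerise the allylic alcohol to a ketone. The fallback separates the two closures; it sets out from 23 and returns at 25. Enyne ring-closing metathesis of 23 under ethene with the first-generation Grubbs catalyst RuCl2(=CHPh)(PCy3)2, which is too unreactive to engage the hindered silyl ether arm, should give the monocyclic triene F1 (ring B closed, vinyl group on C10). A separate diene ring-closing metathesis of F1 with the second-generation catalyst at higher temperature should then close ring A with loss of ethene to give 25.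

**Step 5.** Erosion of the ketene acetal geometry, or leakage through a boat transition state, would give the C4 epimer. The slow formation of the quaternary centre also leaves time for the ketene acetal to decompose. The fallback inverts both the alkene geometry and the carbinol configuration, so that the kinetically favoured (E)-ketene acetal (LiN(iPr)2 in THF alone) is the matching partner. It sets out from 2 and returns at 12. Bromide 2 is converted with Zn and LiCl into the alkylzinc bromide F2. Commercial (2S)-pent-3-yn-2-ol F3 is taken through the hydroalumination–iodination of step 2 to the (Z)-iodide F4. Negishi coupling of F4 with F2 (PdCl2(dppf)) should give the (2S,3Z)-allylic alcohol F5, and propanoylation as in step 4 gives the ester F6. Enolisation and silylation then give the (E)-silyl ketene acetal F7, whose chair rearrangement leads through 11 to the same acid 12.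

**Step 10.** Facial selectivity may be poor, or conjugate reduction may compete. The fallback makes C3 by C–C bond formation followed by inversion; it sets out from 17 and returns at 20. Reduction of 17 with i-Bu2AlH gives the aldehyde F8. Felkin-controlled addition of 18 should give the epimeric (3R)-alcohol F9. Mitsunobu inversion with 4-nitrobenzoic acid gives the (3S)-ester F10, and methanolysis (K2CO3, MeOH) gives 20.

**Step 25.** Deprotonation may compete at C3 or C6', the amide base may attack the dienoate, or the enolate may add to the sulfonimine by-product. The fallback is a Rubottom oxidation that avoids the strong base; it sets out from 39 and returns at 41. Soft enolisation with Me3SiOTf and Et3N gives the cross-conjugated silyl dienol ether F11. Dimethyldioxirane epoxidises its most electron-rich double bond to the silyloxy epoxide F12, and mildly acidic aqueous work-up opens F12 to 41.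

## Further compounds

F1 | step 14 | (1RS,4R)-3-ethenyl-4-methyl-4-[(2R,3S)-3-{[tert-butyl(dimethyl)silyl]oxy}pent-4-en-2-yl]cyclohex-2-en-1-ol | C=C[C@H](O[Si](C)(C)C(C)(C)C)[C@H](C)[C@@]1(C)CCC(O)C=C1C=C
F2 | step 5 | [2-(1,3-dioxolan-2-yl)ethyl]zinc bromide | Br[Zn]CCC1OCCO1
F3 | step 5 | (2S)-pent-3-yn-2-ol | C[C@H](O)C#CC
F4 | step 5 | (2S,3Z)-4-iodopent-3-en-2-ol | C[C@H](O)/C=C(\I)C
F5 | step 5 | (2S,3Z)-6-(1,3-dioxolan-2-yl)-4-methylhex-3-en-2-ol | C[C@H](O)/C=C(/C)CCC1OCCO1
F6 | step 5 | (2S,3Z)-6-(1,3-dioxolan-2-yl)-4-methylhex-3-en-2-yl propanoate | CCC(=O)O[C@@H](C)/C=C(/C)CCC1OCCO1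
F7 | step 5 | {[(1E)-1-{[(2S,3Z)-6-(1,3-dioxolan-2-yl)-4-methylhex-3-en-2-yl]oxy}prop-1-en-1-yl]oxy}trimethylsilane | C/C=C(/O[Si](C)(C)C)O[C@@H](C)/C=C(/C)CCC1OCCO1
F8 | step 10 | (2R,3R)-3-[2-(1,3-dioxolan-2-yl)ethyl]-2,3-dimethylpent-4-ynal | O=C[C@H](C)[C@](C)(C#C)CCC1OCCO1
F9 | step 10 | (3R,4R,5R)-7-(1,3-dioxolan-2-yl)-5-ethynyl-4,5-dimethylhept-1-en-3-ol | C=C[C@@H](O)[C@H](C)[C@](C)(C#C)CCC1OCCO1
F10 | step 10 | (3S,4R,5R)-7-(1,3-dioxolan-2-yl)-5-ethynyl-4,5-dimethylhept-1-en-3-yl 4-nitrobenzoate | O=C(O[C@@H](C=C)[C@H](C)[C@](C)(C#C)CCC1OCCO1)c1ccc(cc1)[N+](=O)[O-]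
F11 | step 25 | trimethylsilyl dienol ether of 39 (C7=C8–OSiMe3) | CC[C@H](/C=C/C=C/C(=O)O[C@H]1C=CC2=CC(O[Si](C)(C)C)=CC[C@]2(C)[C@H]1C)CO[Si](C)(C)C(C)(C)C
F12 | step 25 | 7,8-epoxy-8-(trimethylsilyloxy) derivative of F11 | CC[C@H](/C=C/C=C/C(=O)O[C@H]1C=CC2=CC3(O[Si](C)(C)C)OC3C[C@]2(C)[C@H]1C)CO[Si](C)(C)C(C)(C)C
A1 | alternative 1 | (1R,2S,8aR)-1,8a-dimethyl-6-oxo-1,2,6,7,8,8a-hexahydronaphthalen-2-yl benzoate | O=C(O[C@H]1C=CC2=CC(=O)CC[C@]2(C)[C@H]1C)c1ccccc1
A2 | alternative 1 | 3-[(1R,5S,6R)-5-(benzoyloxy)-1,6-dimethyl-2-methylidenecyclohex-3-en-1-yl]propanoic acid | O=C(O[C@H]1C=CC(=C)[C@](C)(CCC(=O)O)[C@H]1C)c1ccccc1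
A3 | alternative 1 | mixed anhydride of A2 with trifluoroacetic acid | O=C(O[C@H]1C=CC(=C)[C@](C)(CCC(=O)OC(=O)C(F)(F)F)[C@H]1C)c1ccccc1
A4 | alternative 2 | (1R,2S,8aS)-7-{[tert-butyl(dimethyl)silyl]oxy}-1,8a-dimethyl-6-oxo-1,2,6,8a-tetrahydronaphthalen-2-yl (2E,4E,6R)-6-(hydroxymethyl)octa-2,4-dienoate | CC[C@H](/C=C/C=C/C(=O)O[C@H]1C=CC2=CC(=O)C(O[Si](C)(C)C(C)(C)C)=C[C@]2(C)[C@H]1C)CO
A5 | alternative 2 | (1R,2S,8aS)-7-{[tert-butyl(dimethyl)silyl]oxy}-1,8a-dimethyl-6-oxo-1,2,6,8a-tetrahydronaphthalen-2-yl (2E)-4-(diethoxyphosphoryl)but-2-enoate | CCOP(=O)(OCC)C/C=C/C(=O)O[C@H]1C=CC2=CC(=O)C(O[Si](C)(C)C(C)(C)C)=C[C@]2(C)[C@H]1C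
A6 | alternative 2 | butanal | CCCC=O
A7 | alternative 2 | formaldehyde | C=O
A8 | alternative 2 | (2S)-2-(hydroxymethyl)butanal | CC[C@H](C=O)CO
A9 | alternative 3 | (4aR,5R,6S)-6-{[tert-butyl(dimethyl)silyl]oxy}-4a,5-dimethyl-5,6-dihydronaphthalen-2(4aH)-one | CC(C)(C)[Si](C)(C)O[C@H]1C=CC2=CC(=O)C=C[C@]2(C)[C@H]1C
A10 | alternative 3 | 4-[(2R,3R,4Z)-3-{[tert-butyl(dimethyl)silyl]oxy}-5-iodopent-4-en-2-yl]-4-methylcyclohexa-2,5-dien-1-one | CC(C)(C)[Si](C)(C)O[C@@H](/C=C\I)[C@H](C)C1(C)C=CC(=O)C=C1
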